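The route rests on cutting the pyran ring of the B-ring 2H-chromene between the aryl carbon C4' (C8a of the chromene) and the ring oxygen. One photochemical operation turns an E-3-hydroxy-3-methylbutenyl side chain at C5' into that ring: sensitised E→Z isomerisation, one-electron oxidation of the 4-methoxystyrene unit (C2'-OMe para to the C5' alkene), attack of the tertiary hydroxyl on C4'–H and loss of H2. The feature exploited is this para OMe/alkenyl relationship, which makes C4' electrophilic in the radical cation. The precursor is a 5,7-dimethoxyisoflavone with no leaving group at C4'. C3 is set afterwards by asymmetric transfer hydrogenation under dynamic kinetic resolution, then re-oxidation and 5-O-demethylation.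

Key step: step 3

Remark on the chemistry: locants C1'–C6' refer to ring B (C1' bonded to C3 of the chromanone, C2' carrying OMe). The C3 centre of the target is (S) by the CIP order C4 > C2 > C1' > H. Compounds 1, 2 and 5 are assumed to be commercial.

Step 1
Reactants: 1 3,5-dimethoxyphenol; 2 2-(5-bromo-2-methoxyphenyl)acetic acid
Product: 4 3-(5-bromo-2-methoxyphenyl)-5,7-dimethoxy-4H-chromen-4-one, via deoxybenzoin 3 (not isolated)
Conditions: BF3·OEt2 (solvent), 85 °C; then DMF, MsCl, 80 °C
Reagents that add atoms: N,N-dimethylformamide, CN(C)C=O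
Why: Friedel–Crafts acylation ortho to the phenol (held as the BF2 chelate) is followed in the same pot by Vilsmeier-type C1 insertion and ring closure, the deoxybenzoin route to isoflavones.

Step 2
Reactants: 4 3-(5-bromo-2-methoxyphenyl)-5,7-dimethoxy-4H-chromen-4-one; 5 2-methylbut-3-en-2-ol
Product: 6 (E)-3-[5-(3-hydroxy-3-methylbut-1-en-1-yl)-2-methoxyphenyl]-5,7-dimethoxy-4H-chromen-4-one
Conditions: Pd(OAc)2 (5 mol%), P(o-tol)3 (10 mol%), Et3N, DMF, 100 °C
Reagents that add atoms: none
Why: Mizoroki–Heck reaction in which the aryl group adds to the terminal alkene carbon and β-hydride elimination can only give the E-styrene, because the carbinol carbon is quaternary.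

Step 3
Reactants: 6 (E)-3-[5-(3-hydroxy-3-methylbut-1-en-1-yl)-2-methoxyphenyl]-5,7-dimethoxy-4H-chromen-4-one
Product: 8 5,7-dimethoxy-3-(7-methoxy-2,2-dimethyl-2H-chromen-6-yl)-4H-chromen-4-one, via Z-alkenol 7 (not isolated)
Conditions: Ir(ppy)3 (1 mol%), MeCN (0.02 M), 450 nm LEDs, Ar, rt; then 9-mesityl-3,6-di-tert-butyl-10-phenylacridinium BF4 (5 mol%), Co(dmgH)2pyCl (5 mol%), 2,6-lutidine (20 mol%), 450 nm LEDs, rt
Reagents that add atoms: none
Why: Proposed new method: triplet energy transfer from photoexcited Ir(ppy)3 should convert the E-styrene 6 into the twisted Z isomer 7 (a known contra-thermodynamic E→Z isomerisation), which brings the tertiary hydroxyl within reach of C4'; the excited acridinium then removes one electron from the 4-methoxystyrene unit, the radical cation carries positive charge on the ring carbons ortho to the alkenyl group, and the hydroxyl oxygen adds to C4' in a 6-endo-trig closure that forms the pyran ring. The cyclohexadienyl radical so formed hands its hydrogen (as electron and proton) to the cobaloxime Co(dmgH)2pyCl, which turns over the acridine radical and releases H2, so the arene is restored without an external oxidant. The closest known reactions are the riboflavin-photocatalysed E→Z isomerisation/oxidative cyclisation of E-cinnamic acids to coumarins, where a carboxyl oxygen closes onto the ortho C–H carbon, and the acridinium/cobaloxime dehydrogenative coupling of styrene radical cations with alcohols; closure of a tertiary allylic alcohol onto an arene C–H bond to give a 2H-chromene has not been shown. No stereocentre is formed. The step needs site selectivity (C4' over C6') and chemoselectivity (ring B styrene over the dimethoxychromone): C6' is flanked by the chromone at C1' whereas C4' has only C3'–H on its free side, the anethole-type styrene is the most easily oxidised π system, the quaternary carbinol carbon leaves no allylic C–H to be lost, and the oxygen cannot reach either alkene carbon in a ring larger than four.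

Step 4
Reactants: 8 5,7-dimethoxy-3-(7-methoxy-2,2-dimethyl-2H-chromen-6-yl)-4H-chromen-4-one
Product: 10 (3S,4S)-5,7-dimethoxy-3-(7-methoxy-2,2-dimethyl-2H-chromen-6-yl)chroman-4-ol, via racemic isoflavanone 9 (not isolated)
Conditions: RuCl[(S,S)-TsDPEN](p-cymene) (5 mol%), HCO2H/Et3N (5:2), EtOAc, 40 °C
Reagents that add atoms: none
Why: Noyori–Ikariya asymmetric transfer hydrogenation run as a cascade: Ru–H 1,4-reduction of the chromone gives isoflavanone 9, whose C3 epimerises fast under Et3N, and the (S,S)-catalyst should reduce the (3S)-ketone faster with hydride delivery to C4 anti to the aryl group (dynamic kinetic resolution), so both centres are set by the catalyst as cis-(3S,4S).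

Step 5
Reactants: 10 (3S,4S)-5,7-dimethoxy-3-(7-methoxy-2,2-dimethyl-2H-chromen-6-yl)chroman-4-ol
Product: 11 (3S)-5,7-dimethoxy-3-(7-methoxy-2,2-dimethyl-2H-chromen-6-yl)chroman-4-one
Conditions: Dess–Martin periodinane (1.3 equiv), CH2Cl2, 0 °C → rt
Reagents that add atoms: none
Why: Dess–Martin oxidation of the benzylic alcohol under non-basic conditions removes the auxiliary C4 centre without enolising the ketone, so C3 should stay (S).

Step 6
Reactants: 11 (3S)-5,7-dimethoxy-3-(7-methoxy-2,2-dimethyl-2H-chromen-6-yl)chroman-4-one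
Product: 12 (3S)-5-hydroxy-7-methoxy-3-(7-methoxy-2,2-dimethyl-2H-chromen-6-yl)chroman-4-one
Conditions: BCl3 (1 M in CH2Cl2, 2 equiv), CH2Cl2, −78 → −20 °C; pH 7 buffer quench
Reagents that add atoms: none
Why: Chelation-controlled Lewis-acid ether cleavage: BCl3 bridges the C4 carbonyl and O5, so only the peri 5-OMe should be cleaved at low temperature, while the other aryl ethers, the chromene and the C3 centre (no base present) are left alone.

Compound list
1 | 3,5-dimethoxyphenol | COc1cc(O)cc(OC)c1 | starting material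
2 | 2-(5-bromo-2-methoxyphenyl)acetic acid | COc1ccc(Br)cc1CC(=O)O | starting material
3 | 2-(5-bromo-2-methoxyphenyl)-1-(2-hydroxy-4,6-dimethoxyphenyl)ethan-1-one | COc1cc(O)c(C(=O)Cc2cc(Br)ccc2OC)c(OC)c1 | intermediate
4 | 3-(5-bromo-2-methoxyphenyl)-5,7-dimethoxy-4H-chromen-4-one | COc1cc(OC)c2c(c1)occ(-c1cc(Br)ccc1OC)c2=O | intermediate
5 | 2-methylbut-3-en-2-ol | C=CC(C)(C)O | starting material
6 | (E)-3-[5-(3-hydroxy-3-methylbut-1-en-1-yl)-2-methoxyphenyl]-5,7-dimethoxy-4H-chromen-4-one | COc1cc(OC)c2c(c1)occ(-c1cc(/C=C/C(C)(C)O)ccc1OC)c2=O | intermediate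
7 | (Z)-3-[5-(3-hydroxy-3-methylbut-1-en-1-yl)-2-methoxyphenyl]-5,7-dimethoxy-4H-chromen-4-one | COc1cc(OC)c2c(c1)occ(-c1cc(/C=C\C(C)(C)O)ccc1OC)c2=O | intermediate
8 | 5,7-dimethoxy-3-(7-methoxy-2,2-dimethyl-2H-chromen-6-yl)-4H-chromen-4-one | COc1cc(OC)c2c(c1)occ(-c1cc3c(cc1OC)OC(C)(C)C=C3)c2=O | intermediate
9 | rac-5,7-dimethoxy-3-(7-methoxy-2,2-dimethyl-2H-chromen-6-yl)chroman-4-one | COc1cc(OC)c2c(c1)OCC(c1cc3c(cc1OC)OC(C)(C)C=C3)C2=O | intermediate
10 | (3S,4S)-5,7-dimethoxy-3-(7-methoxy-2,2-dimethyl-2H-chromen-6-yl)chroman-4-ol (cis) | COc1cc(OC)c2c(c1)OC[C@H](c1cc3c(cc1OC)OC(C)(C)C=C3)[C@@H]2O | intermediate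
11 | (3S)-5,7-dimethoxy-3-(7-methoxy-2,2-dimethyl-2H-chromen-6-yl)chroman-4-one | COc1cc(OC)c2c(c1)OC[C@H](c1cc3c(cc1OC)OC(C)(C)C=C3)C2=O | intermediate
12 | (3S)-5-hydroxy-7-methoxy-3-(7-methoxy-2,2-dimethyl-2H-chromen-6-yl)chroman-4-one | COc1cc(O)c2c(c1)OC[C@H](c1cc3c(cc1OC)OC(C)(C)C=C3)C2=O | target

Total step count: 6
Longest linear sequence: 6 steps (1 → 4 → 6 → 8 → 10 → 11 → 12)

Steps most likely to fail

Step 3. The radical cation may return to the E-alkene or dimerise faster than the hydroxyl closes onto C4', or closure may take place at C6'. The fallback keeps the same ring-closing bond but replaces C–H by a halide and uses known chemistry; it sets out from 1 and comes back at 8. Bromination (Br2, AcOH, rt) of commercial 2-(4-chloro-2-methoxyphenyl)acetic acid (COc1cc(Cl)ccc1CC(=O)O) para to the methoxy group would give 2-(5-bromo-4-chloro-2-methoxyphenyl)acetic acid F1. Acylation of 1 with F1 under the conditions of step 1 would pass through 2-(5-bromo-4-chloro-2-methoxyphenyl)-1-(2-hydroxy-4,6-dimethoxyphenyl)ethan-1-one F2, not isolated, to 3-(5-bromo-4-chloro-2-methoxyphenyl)-5,7-dimethoxy-4H-chromen-4-one F3. Sonogashira coupling at the C–Br bond with 2-methylbut-3-yn-2-ol (Pd(PPh3)2Cl2, CuI, Et3N, 60 °C) would give 3-[4-chloro-5-(3-hydroxy-3-methylbut-1-yn-1-yl)-2-methoxyphenyl]-5,7-dimethoxy-4H-chromen-4-one F4. Semihydrogenation (H2, Pd/CaCO3 poisoned with Pb(OAc)2, quinoline, EtOAc) would give (Z)-3-[4-chloro-5-(3-hydroxy-3-methylbut-1-en-1-yl)-2-methoxyphenyl]-5,7-dimethoxy-4H-chromen-4-one F5. Intramolecular Buchwald–Hartwig etherification of the aryl chloride by the tertiary alcohol (Pd(OAc)2, 2-(di-tert-butylphosphino)-1,1'-binaphthyl, Cs2CO3, toluene, 80 °C) would then close the C4'–O bond and give 8.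

Step 4. The 1,4-reduction of the electron-rich 5,7-dimethoxychromone may stall, or the hindered ketone may be reduced with poor enantiomer discrimination. The fallback sets C3 by enantioselective protonation instead of reduction; it sets out from 8 and comes back at 11, so step 5 is not needed. Conjugate reduction with LiBH(s-Bu)3 (THF, −78 °C) and trapping of the enolate with TMSCl/Et3N would give [5,7-dimethoxy-3-(7-methoxy-2,2-dimethyl-2H-chromen-6-yl)-2H-chromen-4-yl]oxy-trimethylsilane F6. Catalytic enantioselective protonation of this silyl enol ether (BINOL-derived N-triflyl thiophosphoramide, 10 mol%, phenol as stoichiometric proton source, toluene, rt), a known reaction of silyl enol ethers of 2-aryl cyclic ketones, would give 11; the catalyst enantiomer that delivers (S) would be fixed in a trial run.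

Step 6. The boron chelate may enolise and erode the C3 configuration, or the Lewis acid and the HCl set free may attack the chromene. The fallback moves the demethylation ahead of the stereocentre and carries O5 as an acetal; it sets out from 8 and comes back at 12.
- MgI2·OEt2 (toluene, 80 °C) would cleave only the peri ether of 8 and give 5-hydroxy-7-methoxy-3-(7-methoxy-2,2-dimethyl-2H-chromen-6-yl)-4H-chromen-4-one F7.
- NaH, MOMCl (DMF, 0 °C) would give 7-methoxy-5-(methoxymethoxy)-3-(7-methoxy-2,2-dimethyl-2H-chromen-6-yl)-4H-chromen-4-one F8.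
- Transfer hydrogenation as in step 4 would pass through rac-7-methoxy-5-(methoxymethoxy)-3-(7-methoxy-2,2-dimethyl-2H-chromen-6-yl)chroman-4-one F9, not isolated, to (3S,4S)-7-methoxy-5-(methoxymethoxy)-3-(7-methoxy-2,2-dimethyl-2H-chromen-6-yl)chroman-4-ol F10.
- Dess–Martin oxidation as in step 5 would give (3S)-7-methoxy-5-(methoxymethoxy)-3-(7-methoxy-2,2-dimethyl-2H-chromen-6-yl)chroman-4-one F11.
- Dilute HCl in MeOH at rt would remove the peri acetal, which is labile next to the carbonyl, and give 12.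

Further compounds
F1 | step 3 | 2-(5-bromo-4-chloro-2-methoxyphenyl)acetic acid | COc1cc(Cl)c(Br)cc1CC(=O)O
F2 | step 3 | 2-(5-bromo-4-chloro-2-methoxyphenyl)-1-(2-hydroxy-4,6-dimethoxyphenyl)ethan-1-one | COc1cc(O)c(C(=O)Cc2cc(Br)c(Cl)cc2OC)c(OC)c1
F3 | step 3 | 3-(5-bromo-4-chloro-2-methoxyphenyl)-5,7-dimethoxy-4H-chromen-4-one | COc1cc(OC)c2c(c1)occ(-c1cc(Br)c(Cl)cc1OC)c2=O
F4 | step 3 | 3-[4-chloro-5-(3-hydroxy-3-methylbut-1-yn-1-yl)-2-methoxyphenyl]-5,7-dimethoxy-4H-chromen-4-one | COc1cc(OC)c2c(c1)occ(-c1cc(C#CC(C)(C)O)c(Cl)cc1OC)c2=O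
F5 | step 3 | (Z)-3-[4-chloro-5-(3-hydroxy-3-methylbut-1-en-1-yl)-2-methoxyphenyl]-5,7-dimethoxy-4H-chromen-4-one | COc1cc(OC)c2c(c1)occ(-c1cc(/C=C\C(C)(C)O)c(Cl)cc1OC)c2=O
F6 | step 4 | [5,7-dimethoxy-3-(7-methoxy-2,2-dimethyl-2H-chromen-6-yl)-2H-chromen-4-yl]oxy-trimethylsilane | COc1cc(OC)c2c(c1)OCC(c1cc3c(cc1OC)OC(C)(C)C=C3)=C2O[Si](C)(C)C
F7 | step 6 | 5-hydroxy-7-methoxy-3-(7-methoxy-2,2-dimethyl-2H-chromen-6-yl)-4H-chromen-4-one | COc1cc(O)c2c(c1)occ(-c1cc3c(cc1OC)OC(C)(C)C=C3)c2=O
F8 | step 6 | 7-methoxy-5-(methoxymethoxy)-3-(7-methoxy-2,2-dimethyl-2H-chromen-6-yl)-4H-chromen-4-one | COc1cc(OCOC)c2c(c1)occ(-c1cc3c(cc1OC)OC(C)(C)C=C3)c2=O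
F9 | step 6 | rac-7-methoxy-5-(methoxymethoxy)-3-(7-methoxy-2,2-dimethyl-2H-chromen-6-yl)chroman-4-one | COc1cc(OCOC)c2c(c1)OCC(c1cc3c(cc1OC)OC(C)(C)C=C3)C2=O
F10 | step 6 | (3S,4S)-7-methoxy-5-(methoxymethoxy)-3-(7-methoxy-2,2-dimethyl-2H-chromen-6-yl)chroman-4-ol | COc1cc(OCOC)c2c(c1)OC[C@H](c1cc3c(cc1OC)OC(C)(C)C=C3)[C@@H]2O
F11 | step 6 | (3S)-7-methoxy-5-(methoxymethoxy)-3-(7-methoxy-2,2-dimethyl-2H-chromen-6-yl)chroman-4-one | COc1cc(OCOC)c2c(c1)OC[C@H](c1cc3c(cc1OC)OC(C)(C)C=C3)C2=O
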